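The ketone linking ring A to the chain is disconnected by aryne chemistry: C1 and the phenolic oxygen on C2' of the target are the carbon and one oxygen of a single carboxyl group, and the C6' oxygen flanks the aryne to steer it. In one operation, fluoride releases 3,5-bis(methoxymethoxy)benzyne, the C20 carboxylate adds at C2' and the C1' anion takes the acyl group, forming the C2'–O and C1'–C1 bonds of the ortho-hydroxyaryl ketone. The precursors are a 2-silylaryl triflate from phloroglucinol and (17R)-17-(methoxymethoxy)arachidonic acid, built by copper-mediated skipped-alkyne couplings and semihydrogenation; every protecting group is a fluoride-inert acetal, removed in one final step.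

Key step: step 14

Remark: chain atoms are C1–C20 from the ketone carbon and ring A atoms C1'–C6' from the acylated carbon; the C17 hydroxyl is carried as a methoxymethyl ether and not as a silyl ether, because step 14 uses excess fluoride above 100 °C and a freed alkoxide would be arylated, while all three acetals still fall in one acid step.

Step 1
Reactants: 1 phloroglucinol
Product: 2 3,5-bis(methoxymethoxy)phenol
Conditions: MOMCl (2.0 equiv), i-Pr2NEt, DMF/CH2Cl2, 0 °C → rt; chromatography
Reagents that add atoms: chloromethyl methyl ether, COCCl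
Why: Base-mediated O-alkylation (Williamson-type acetal formation) of the threefold-symmetric triol with two equivalents of electrophile should give the bis-ether as the main component of a separable mono/bis/tris mixture, which is acceptable for the first step on an inexpensive material.

Step 2
Reactants: 2 3,5-bis(methoxymethoxy)phenol
Product: 3 3,5-bis(methoxymethoxy)phenyl isopropylcarbamate
Conditions: i-PrNCO, Et3N (cat.), CH2Cl2, rt
Reagents that add atoms: isopropyl isocyanate, CC(C)N=C=O
Why: Amine-catalysed addition of the free phenol to the isocyanate installs a secondary carbamate that serves as a removable directing group for ortho-metalation.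

Step 3
Reactants: 3 3,5-bis(methoxymethoxy)phenyl isopropylcarbamate
Product: 7 3,5-bis(methoxymethoxy)-2-(trimethylsilyl)phenyl isopropylcarbamate, via N-silyl carbamate 4 (not isolated), via aryllithium 5 (not isolated), via bis-silyl carbamate 6 (not isolated)
Conditions: TBSOTf (1.05 equiv), TMEDA, Et2O, 0 °C → rt; n-BuLi, TMEDA, −78 °C; Me3SiCl, −78 °C → rt; aq. NH4Cl
Reagents that add atoms: chlorotrimethylsilane, C[Si](C)(C)Cl
Why: In situ N-silylation blocks elimination of the secondary carbamate and makes it the strongest directing group on the ring, so directed ortho-metalation should occur between the carbamate and a methoxymethoxy group, the aryllithium is trapped by Me3SiCl, and the labile N–Si bond is lost on the mild aqueous work-up.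

Step 4
Reactants: 7 3,5-bis(methoxymethoxy)-2-(trimethylsilyl)phenyl isopropylcarbamate
Product: 9 3,5-bis(methoxymethoxy)-2-(trimethylsilyl)phenyl trifluoromethanesulfonate, via silylphenol 8 (not isolated)
Conditions: DBU, Et2NH, MeCN, 40 °C; then PhNTf2, rt
Reagents that add atoms: N-phenylbis(trifluoromethanesulfonimide), O=S(=O)(N(c1ccccc1)S(=O)(=O)C(F)(F)F)C(F)(F)F
Why: DBU triggers E1cB loss of the carbamoyl unit (trapped by Et2NH as a urea) and the freed 2-silylphenoxide is triflated in the same flask, a standard one-pot entry to ortho-silylaryl triflates that never exposes the acid-sensitive arylsilane to acid.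

Step 5
Reactants: 10 (R)-1,2-epoxypentane; 11 lithium acetylide ethylenediamine complex (LiC≡CH·H2NCH2CH2NH2)
Product: 12 (R)-hept-1-yn-4-ol
Conditions: DMSO, 0 °C → rt; then H2O
Reagents that add atoms: none
Why: SN2 opening of the terminal epoxide at its unsubstituted carbon by the acetylide leaves the C–O bond of the stereocenter untouched, so the R configuration of 10 becomes C17 (R) of the target.

Step 6
Reactants: 12 (R)-hept-1-yn-4-ol
Product: 13 (R)-4-(methoxymethoxy)hept-1-yne
Conditions: MOMCl, i-Pr2NEt, CH2Cl2, 0 °C → rt
Reagents that add atoms: chloromethyl methyl ether, COCCl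
Why: Standard acetal protection of a secondary alcohol gives an ether that is inert to carbonate, hydrogenation, hydroxide and fluoride and is cleaved together with the aryl acetals at the end.

Step 7
Reactants: 14 methyl hex-5-ynoate; 15 4-chlorobut-2-yn-1-ol
Product: 16 methyl 10-hydroxydeca-5,8-diynoate
Conditions: CuI, NaI, Cs2CO3, DMF, rt
Reagents that add atoms: none
Why: Copper-mediated coupling of a terminal alkyne with a propargylic halide under carbonate conditions (copper acetylide displaces the halide, iodide assisting) forms the C6–C7 bond of a skipped diyne without allene formation and tolerates the free alcohol and the ester.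

Step 8
Reactants: 16 methyl 10-hydroxydeca-5,8-diynoate
Product: 17 methyl 10-bromodeca-5,8-diynoate
Conditions: CBr4, PPh3, CH2Cl2, −20 → 0 °C
Reagents that add atoms: carbon tetrabromide, BrC(Br)(Br)Br
Why: The Appel reaction converts the primary propargylic alcohol into the bromide under neutral conditions that leave the base-sensitive skipped diyne intact.

Step 9
Reactants: 17 methyl 10-bromodeca-5,8-diynoate; 18 propargyl alcohol
Product: 19 methyl 13-hydroxytrideca-5,8,11-triynoate
Conditions: CuI, NaI, Cs2CO3, DMF, rt
Reagents that add atoms: none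
Why: The same copper-mediated alkyne–propargyl halide coupling forms the C10–C11 bond and extends the skipped array by one alkyne, again carrying the next hydroxyl handle.

Step 10
Reactants: 19 methyl 13-hydroxytrideca-5,8,11-triynoate
Product: 20 methyl 13-bromotrideca-5,8,11-triynoate
Conditions: CBr4, PPh3, CH2Cl2, −20 → 0 °C
Reagents that add atoms: carbon tetrabromide, BrC(Br)(Br)Br
Why: A second Appel bromination under neutral, cold conditions activates C13 while avoiding base-induced isomerisation of the skipped triyne, which is used at once.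

Step 11
Reactants: 20 methyl 13-bromotrideca-5,8,11-triynoate; 13 (R)-4-(methoxymethoxy)hept-1-yne
Product: 21 methyl (17R)-17-(methoxymethoxy)icosa-5,8,11,14-tetraynoate
Conditions: CuI, NaI, Cs2CO3, DMF, 0 °C → rt
Reagents that add atoms: none
Why: The copper-mediated coupling joins the achiral C1–C13 triyne to the chiral C14–C20 alkyne through the C13–C14 bond, the stereocenter being remote from the reacting carbon and untouched by the mild base.

Step 12
Reactants: 21 methyl (17R)-17-(methoxymethoxy)icosa-5,8,11,14-tetraynoate
Product: 22 methyl (5Z,8Z,11Z,14Z,17R)-17-(methoxymethoxy)icosa-5,8,11,14-tetraenoate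
Conditions: H2 (1 atm), nickel boride (Ni2B) from Ni(OAc)2·4H2O/NaBH4 (cat.), H2NCH2CH2NH2, EtOH, rt
Reagents that add atoms: none
Why: Catalytic semihydrogenation on amine-poisoned nickel boride delivers hydrogen syn to each alkyne and binds the resulting alkenes weakly, the standard way to turn skipped polyynes into all-Z skipped polyenes, so the four Z double bonds are set by cis-addition on the catalyst surface.

Step 13
Reactants: 22 methyl (5Z,8Z,11Z,14Z,17R)-17-(methoxymethoxy)icosa-5,8,11,14-tetraenoate
Product: 23 (5Z,8Z,11Z,14Z,17R)-17-(methoxymethoxy)icosa-5,8,11,14-tetraenoic acid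
Conditions: LiOH, THF/MeOH/H2O, 0 °C → rt, Ar; aq. HCl to pH 4, 0 °C
Reagents that add atoms: lithium hydroxide, [Li+].[OH-]
Why: Saponification of the methyl ester at ambient temperature leaves the acetal and the skipped Z-olefins unchanged, and acidification only to pH 4 spares the methoxymethyl ether.

Step 14
Reactants: 9 3,5-bis(methoxymethoxy)-2-(trimethylsilyl)phenyl trifluoromethanesulfonate (1.3 equiv); 23 (5Z,8Z,11Z,14Z,17R)-17-(methoxymethoxy)icosa-5,8,11,14-tetraenoic acid
Product: 25 (5Z,8Z,11Z,14Z,17R)-1-[2-hydroxy-4,6-bis(methoxymethoxy)phenyl]-17-(methoxymethoxy)icosa-5,8,11,14-tetraen-1-one, via aryne 24 (not isolated)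
Conditions: CsF (4 equiv), THF (degassed), sealed tube, 110 → 125 °C, Ar
Reagents that add atoms: none
Why: Fluoride strips the trimethylsilyl group of 9 and triflate departs to give aryne 24 across C1'–C2'; the carboxylate of 23 adds through oxygen at C2' because the inductively withdrawing methoxymethoxy group on C6' polarises the strained triple bond so that the carbanion develops at C1' beside that oxygen, the opposing pull of the remote C4' oxygen being weaker. The C1' anion then attacks the carbonyl of the aryl ester just formed (4-exo-trig, a transient four-membered alkoxide, no ring persists), and ring opening gives the chelated 2'-phenoxide ketone, so the C2'–O and C1'–C1 bonds arise in one operation. The closest known reaction type is the fluoride-induced aryne insertion into the C–O bond of carboxylic acids, which gives ortho-hydroxyaryl ketones from aliphatic acids, combined with the established preference of 3-alkoxyarynes for nucleophilic attack at the carbon remote from the alkoxy group. Acyl transfer must outrun protonation of the aryl anion, hence aprotic tetrahydrofuran and no acetonitrile, and the anionic carboxylate must outcompete ene reaction of the aryne with the skipped polyene, which the sparing solubility of CsF (slow aryne release) favours. No stereocenter is formed, C17 and the Z-olefins are not involved, and the three acetals are inert to fluoride and to the short-lived aryl anion.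

Step 15
Reactants: 25 (5Z,8Z,11Z,14Z,17R)-1-[2-hydroxy-4,6-bis(methoxymethoxy)phenyl]-17-(methoxymethoxy)icosa-5,8,11,14-tetraen-1-one
Product: 26 (5Z,8Z,11Z,14Z,17R)-17-hydroxy-1-(2,4,6-trihydroxyphenyl)icosa-5,8,11,14-tetraen-1-one
Conditions: HCl (3 M in MeOH), THF, 45 °C, Ar
Reagents that add atoms: none
Why: Acid-catalysed transacetalisation to methanol cleaves the two aryl and the C17 methoxymethyl ethers in one operation, while the ketone, the skipped Z-olefins and the secondary carbinol centre (whose C–O bond is never broken) are unaffected.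

Compound list
1 | phloroglucinol | Oc1cc(O)cc(O)c1 | starting material
2 | 3,5-bis(methoxymethoxy)phenol | COCOc1cc(O)cc(OCOC)c1 | intermediate
3 | 3,5-bis(methoxymethoxy)phenyl isopropylcarbamate | CC(C)NC(=O)Oc1cc(OCOC)cc(OCOC)c1 | intermediate
4 | 3,5-bis(methoxymethoxy)phenyl N-(tert-butyldimethylsilyl)-N-isopropylcarbamate | CC(C)N(C(=O)Oc1cc(OCOC)cc(OCOC)c1)[Si](C)(C)C(C)(C)C | intermediate
5 | 2-lithio-3,5-bis(methoxymethoxy)phenyl N-(tert-butyldimethylsilyl)-N-isopropylcarbamate | CC(C)N(C(=O)Oc1cc(OCOC)cc(OCOC)c1[Li])[Si](C)(C)C(C)(C)C | intermediate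
6 | 3,5-bis(methoxymethoxy)-2-(trimethylsilyl)phenyl N-(tert-butyldimethylsilyl)-N-isopropylcarbamate | CC(C)N(C(=O)Oc1cc(OCOC)cc(OCOC)c1[Si](C)(C)C)[Si](C)(C)C(C)(C)C | intermediate
7 | 3,5-bis(methoxymethoxy)-2-(trimethylsilyl)phenyl isopropylcarbamate | CC(C)NC(=O)Oc1cc(OCOC)cc(OCOC)c1[Si](C)(C)C | intermediate
8 | 3,5-bis(methoxymethoxy)-2-(trimethylsilyl)phenol | COCOc1cc(O)c([Si](C)(C)C)c(OCOC)c1 | intermediate
9 | 3,5-bis(methoxymethoxy)-2-(trimethylsilyl)phenyl trifluoromethanesulfonate | COCOc1cc(OCOC)c([Si](C)(C)C)c(OS(=O)(=O)C(F)(F)F)c1 | intermediate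
10 | (R)-1,2-epoxypentane | CCC[C@@H]1CO1 | starting material
11 | lithium acetylide ethylenediamine complex | [Li+].[C-]#C.NCCN | starting material
12 | (R)-hept-1-yn-4-ol | CCC[C@@H](O)CC#C | intermediate
13 | (R)-4-(methoxymethoxy)hept-1-yne | CCC[C@@H](OCOC)CC#C | intermediate
14 | methyl hex-5-ynoate | C#CCCCC(=O)OC | starting material
15 | 4-chlorobut-2-yn-1-ol | OCC#CCCl | starting material
16 | methyl 10-hydroxydeca-5,8-diynoate | COC(=O)CCCC#CCC#CCO | intermediate
17 | methyl 10-bromodeca-5,8-diynoate | COC(=O)CCCC#CCC#CCBr | intermediate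
18 | propargyl alcohol | C#CCO | starting material
19 | methyl 13-hydroxytrideca-5,8,11-triynoate | COC(=O)CCCC#CCC#CCC#CCO | intermediate
20 | methyl 13-bromotrideca-5,8,11-triynoate | COC(=O)CCCC#CCC#CCC#CCBr | intermediate
21 | methyl (17R)-17-(methoxymethoxy)icosa-5,8,11,14-tetraynoate | CCC[C@@H](OCOC)CC#CCC#CCC#CCC#CCCCC(=O)OC | intermediate
22 | methyl (5Z,8Z,11Z,14Z,17R)-17-(methoxymethoxy)icosa-5,8,11,14-tetraenoate | CCC[C@@H](OCOC)C/C=C\C/C=C\C/C=C\C/C=C\CCCC(=O)OC | intermediate
23 | (5Z,8Z,11Z,14Z,17R)-17-(methoxymethoxy)icosa-5,8,11,14-tetraenoic acid | CCC[C@@H](OCOC)C/C=C\C/C=C\C/C=C\C/C=C\CCCC(=O)O | intermediate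
24 | 3,5-bis(methoxymethoxy)benzyne | C1#CC=C(OCOC)C=C1OCOC | intermediate
25 | (5Z,8Z,11Z,14Z,17R)-1-[2-hydroxy-4,6-bis(methoxymethoxy)phenyl]-17-(methoxymethoxy)icosa-5,8,11,14-tetraen-1-one | CCC[C@@H](OCOC)C/C=C\C/C=C\C/C=C\C/C=C\CCCC(=O)c1c(O)cc(OCOC)cc1OCOC | intermediate
26 | (5Z,8Z,11Z,14Z,17R)-17-hydroxy-1-(2,4,6-trihydroxyphenyl)icosa-5,8,11,14-tetraen-1-one | CCC[C@@H](O)C/C=C\C/C=C\C/C=C\C/C=C\CCCC(=O)c1c(O)cc(O)cc1O | target

Total step count: 15. Longest linear sequence: 9 steps (steps 7 to 15, from methyl hex-5-ynoate 14 to target 26).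

Steps most likely to fail

1. Step 14 (aryne insertion).
   - What may go wrong: the aryl anion is protonated before it reaches the ester carbonyl, leaving only O-arylation; the aryne is consumed by ene reaction at the doubly allylic positions of the polyene; the carboxylate adds at C1'; or prolonged heating erodes the Z-olefins.
   - Fallback: a Weinreb ketone synthesis, setting out from acid 23 and returning at target 26. Amide coupling of 23 with N,O-dimethylhydroxylamine hydrochloride (EDC·HCl, N-methylmorpholine, CH2Cl2) should give (5Z,8Z,11Z,14Z,17R)-N-methoxy-17-(methoxymethoxy)-N-methylicosa-5,8,11,14-tetraenamide F1. Phloroglucinol 1 with excess MOMCl and NaH in DMF gives 1,3,5-tris(methoxymethoxy)benzene F2, which n-BuLi in THF at 0 °C metalates between two acetal oxygens (all three ring positions are equivalent) to 2,4,6-tris(methoxymethoxy)phenyllithium F3. Addition of F3 to F1 at −78 °C should give (5Z,8Z,11Z,14Z,17R)-17-(methoxymethoxy)-1-[2,4,6-tris(methoxymethoxy)phenyl]icosa-5,8,11,14-tetraen-1-one F4, and the acid treatment of step 15 then removes all four acetals to reach 26.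

2. Step 12 (fourfold semihydrogenation).
   - What may go wrong: over-reduction of a double bond, incomplete reduction of one alkyne, or Z to E isomerisation on the catalyst, giving congeners that are hard to separate.
   - Fallback: stoichiometric hydroboration–protonolysis, setting out from tetrayne 21 and returning at ester 22. Dicyclohexylborane (from BH3·SMe2 and cyclohexene, THF, 0 °C) adds once and syn to each internal alkyne, giving methyl (5Z,8Z,11Z,14Z,17R)-6,9,12,15-tetrakis(dicyclohexylboranyl)-17-(methoxymethoxy)icosa-5,8,11,14-tetraenoate F5 (one of several regioisomers, not isolated). Protonolysis of the four alkenyl C–B bonds with acetic acid proceeds with retention and cannot over-reduce, so it should deliver 22.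

3. Step 3 (directed ortho-silylation).
   - What may go wrong: metalation between the two acetal oxygens instead of next to the carbamate, cleavage of an aryl acetal by the silyl triflate, or protodesilylation of the very electron-rich arylsilane on work-up.
   - Fallback: a halogen-based retro-Brook route, setting out from phenol 2 and returning at silyl triflate 9. Amine-catalysed ortho-bromination (NBS, i-Pr2NH cat., CH2Cl2, −78 °C) should give 2-bromo-3,5-bis(methoxymethoxy)phenol F6, and O-silylation with hexamethyldisilazane (THF, 65 °C) gives [2-bromo-3,5-bis(methoxymethoxy)phenoxy]trimethylsilane F7. Bromine–lithium exchange with n-BuLi (THF, −100 → −78 °C) triggers an O-to-C silyl shift (retro-Brook rearrangement) to phenol 8 as its lithium salt, which Tf2O converts into 9.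

Further compounds
F1 | step 14 | (5Z,8Z,11Z,14Z,17R)-N-methoxy-17-(methoxymethoxy)-N-methylicosa-5,8,11,14-tetraenamide | CCC[C@@H](OCOC)C/C=C\C/C=C\C/C=C\C/C=C\CCCC(=O)N(C)OC
F2 | step 14 | 1,3,5-tris(methoxymethoxy)benzene | COCOc1cc(OCOC)cc(OCOC)c1
F3 | step 14 | 2,4,6-tris(methoxymethoxy)phenyllithium | [Li]c1c(OCOC)cc(OCOC)cc1OCOC
F4 | step 14 | (5Z,8Z,11Z,14Z,17R)-17-(methoxymethoxy)-1-[2,4,6-tris(methoxymethoxy)phenyl]icosa-5,8,11,14-tetraen-1-one | CCC[C@@H](OCOC)C/C=C\C/C=C\C/C=C\C/C=C\CCCC(=O)c1c(OCOC)cc(OCOC)cc1OCOC
F5 | step 12 | methyl (5Z,8Z,11Z,14Z,17R)-6,9,12,15-tetrakis(dicyclohexylboranyl)-17-(methoxymethoxy)icosa-5,8,11,14-tetraenoate | CCC[C@@H](OCOC)C/C(B(C1CCCCC1)C1CCCCC1)=C\C/C(B(C1CCCCC1)C1CCCCC1)=C\C/C(B(C1CCCCC1)C1CCCCC1)=C\C/C(B(C1CCCCC1)C1CCCCC1)=C\CCCC(=O)OC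
F6 | step 3 | 2-bromo-3,5-bis(methoxymethoxy)phenol | COCOc1cc(O)c(Br)c(OCOC)c1
F7 | step 3 | [2-bromo-3,5-bis(methoxymethoxy)phenoxy]trimethylsilane | COCOc1cc(O[Si](C)(C)C)c(Br)c(OCOC)c1
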